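The numbers were drawn at random within sensible limits; the run is a simulation.

A flask cannot hold more D.L than the X that has opened, and the rate at which X opens contains neither D nor Z.

    Z + L → Z.L (k1 = 94 L mol⁻¹ s⁻¹)
    L → G (k2 = 0.47 s⁻¹)
    X → L (k3 = 0.012 s⁻¹)
    D + L → D.L (k4 = 170 L mol⁻¹ s⁻¹)
    D + D.L ⇌ D.D.L, settled at all times (K5 = 110 L mol⁻¹)

| flask | X | D | Z | time | remark |
|---|---|---|---|---|---|
| cedar | 5.0 mM | 0.900 equiv (fed, over 30 s) | 1.20 equiv | 50 s | all else is in the flask from the start; the feed brings no volume worth counting |
| birch | 5.0 mM | 0.900 equiv | 1.20 equiv (fed, over 30 s) | 50 s | all else is in the flask from the start; the feed brings no volume worth counting |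
| ash | 5.0 mM | 0.900 equiv | 1.20 equiv | 50 s | everything together at the start |

- what is said of D.L includes D.D.L
- run time (cedar): 50 s

- which flask leads in amount of D.L, in percent of the X charged ("all alike" within 1.5 percentage points) (cedar / birch / ash / all alike)
- how much D.L is there at the end, in percent of the X charged: cedar
- how much D.L is there at the end, in percent of the X charged: birch
- how much D.L is there at the end, in percent of the X charged: ash

I work with the fraction left. The X left at 50 s is 54.9%, so 45.1% has opened, that is, has turned into L.

But L does not wait: its half-life by decay to G alone in ash is 1.5 s, far shorter than the 58 s of X. So I ask how L divides among its exits; capture by D and capture by Z are pseudo-first-order in L while their amounts hold.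

On the charged amounts, D takes L at 0.765 s⁻¹, Z takes it at 0.564 s⁻¹, and decay takes it at 0.47 s⁻¹. So 42.5% is my capture share, the rate of capture by D over the sum of L's exits.

Opened times share gives 19.2% for ash. D is used as ash runs, so I hold that figure a little high.

But the feeds move the share early. Birch starts without Z, so its share starts at 61.9%, above that of ash. Cedar starts without D, so its share starts at zero. I put birch ahead of ash and ash ahead of cedar.

The forecast gives 12.9% for cedar, 20% for birch and 17.8% for ash, and it names birch. It counts that “each product ties up about 1.3 D”, and its ash stands below my figure.

The flasks give 13.2% for cedar, 19.9% for birch and 17.8% for ash, so birch leads.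

Birch reads 1.04 times my figure for ash. The neighbour of birch charged with 12 mM of X keeps the equivalents, so capture by D and by Z speeds up while decay keeps its constant. Its capture share is 50.2%, and the opened fraction stays 45.1%. That gives 22.6%, and the same factor makes it 23.5%. The neighbour reads 24.0%, with G at 7.78% against 14.4% in birch.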